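**Plan**

1. Retrosynthesis: the acetate is removed first, then the dienol side chain (tertiary carbinol from an ester, the C=C from a Horner–Wadsworth–Emmons reaction on a C3 methyl ketone). The 6α,7α-epoxide goes back to a C6=C7 alkene next to an 8α-hydroxyl, and the H-3a/H-4 pair to a C3a=C4 alkene.
2. What remains is a cyclohepta-1,4-diene (C3a=C4, C6=C7; sp3 C5, C8, C8a), the retron of a cis-divinylcyclopropane Cope shift. Cutting C4–C5 and C8–C8a gives a cyclopentenyl carbene (C4 on C3a=C8a) and (E)-1-acetoxy-3-methylbutadiene (C5–C8).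
3. Enabling feature: C4, C3a and C8a of the seven-membered ring are the formyl carbon and the two alkene carbons of the limonene-derived cyclopentene carbaldehyde, and C5, C6(CH3), C7, C8(OAc) map atom for atom onto the dienyl acetate.
4. Forward: ring contraction of (R)-limonene oxide makes the five-membered ring; the isopropenyl group is masked as a diol carbonate; the aldehyde becomes a sulfonylhydrazone; a carbene (4+3) annulation closes the seven-membered ring last; then methanolysis, epoxidation, hydrogenation, glycol cleavage, olefination, methyl addition and acetylation.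
5. Stereochemistry: C3 comes from (R)-limonene; C8/C8a from the boat Cope shift (relative) and the catalyst-controlled carbene face (absolute); C6/C7 from hydroxyl-directed epoxidation; C3a from hydroxyl-directed hydrogenation; both side-chain alkenes E from the stabilised phosphonate.
6. Locants: azulene numbering throughout (C1–C3, C3a, C8a five-membered ring; C4–C8 seven-membered ring; angular methyl on C8a); α is the face opposite to that methyl.

Key step: step 7

Remark: the facial sense that the chiral dirhodium catalyst imposes in step 7 cannot be assigned in advance; one calibration run settles which enantiomer is taken.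
Remark: the carbinol carbon of the diol or carbonate handle on C3 (steps 3 to 10) is carried as a mixture of two epimers and becomes the carbonyl carbon in step 11.

**Route**

Step 1
Reactants: 1 (4R)-limonene 1,2-oxide (cis/trans mixture)
Product: 3 (3R)-6-oxo-3-(prop-1-en-2-yl)heptanal, via trans-diol 2 (not isolated)
Conditions: H5IO6 (1.1 equiv), THF/H2O, 0 °C → rt
Reagents that add atoms: water (O)
Why: Acid-promoted hydrolysis of the epoxide and periodate cleavage of the resulting glycol (Malaprade reaction) should open the six-membered ring to the keto aldehyde without touching the isopropenyl group or the stereocentre.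

Step 2
Reactants: 3 (3R)-6-oxo-3-(prop-1-en-2-yl)heptanal
Product: 4 (5S)-2-methyl-5-(prop-1-en-2-yl)cyclopent-1-ene-1-carbaldehyde
Conditions: piperidine (cat.), AcOH (cat.), toluene, 80 °C
Reagents that add atoms: none
Why: Intramolecular aldol condensation through the aldehyde-derived enamine, which attacks the methyl ketone in a five-membered ring closure and dehydrates, should give the cyclopentene carbaldehyde with the stereocentre carried over from limonene.

Step 3
Reactants: 4 (5S)-2-methyl-5-(prop-1-en-2-yl)cyclopent-1-ene-1-carbaldehyde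
Product: 5 (5R)-5-(1,2-dihydroxypropan-2-yl)-2-methylcyclopent-1-ene-1-carbaldehyde (two epimers at the new carbinol carbon)
Conditions: OsO4 (2 mol %), N-methylmorpholine N-oxide, acetone/H2O, rt
Reagents that add atoms: N-methylmorpholine N-oxide (C[N+]1([O-])CCOCC1); water (O)
Why: Upjohn dihydroxylation should take only the electron-rich 1,1-disubstituted alkene, because the ring alkene is tetrasubstituted and deactivated by the formyl group; the new centre is not controlled and disappears in step 11.

Step 4
Reactants: 5 (5R)-5-(1,2-dihydroxypropan-2-yl)-2-methylcyclopent-1-ene-1-carbaldehyde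
Product: 6 (5R)-2-methyl-5-(4-methyl-2-oxo-1,3-dioxolan-4-yl)cyclopent-1-ene-1-carbaldehyde
Conditions: 1,1'-carbonyldiimidazole, DMAP (cat.), CH2Cl2, rt → 40 °C
Reagents that add atoms: 1,1'-carbonyldiimidazole (O=C(n1ccnc1)n1ccnc1)
Why: Acylation of the primary hydroxyl and ring closure by the tertiary one should give the five-membered cyclic carbonate, which hides both O–H bonds from the carbene of step 7 and is removed by the methanolysis of step 8.

Step 5
Reactants: 6 (5R)-2-methyl-5-(4-methyl-2-oxo-1,3-dioxolan-4-yl)cyclopent-1-ene-1-carbaldehyde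
Product: 7 (E)-N'-{[(5R)-2-methyl-5-(4-methyl-2-oxo-1,3-dioxolan-4-yl)cyclopent-1-en-1-yl]methylidene}-2-(trifluoromethyl)benzenesulfonohydrazide
Conditions: 2-(trifluoromethyl)benzenesulfonohydrazide, MeOH, rt
Reagents that add atoms: 2-(trifluoromethyl)benzenesulfonohydrazide (NNS(=O)(=O)c1ccccc1C(F)(F)F)
Why: Condensation of the aldehyde with the sulfonyl hydrazide should give the (E)-N-sulfonylhydrazone, a Bamford–Stevens-type diazo precursor that releases the diazo compound well below room temperature.

Step 6
Reactants: 8 3-methylbut-2-enal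
Product: 9 (1E)-3-methylbuta-1,3-dien-1-yl acetate
Conditions: t-BuOK, THF, −78 °C; AcCl, −78 °C → rt
Reagents that add atoms: acetyl chloride (CC(Cl)=O)
Why: γ-Deprotonation of the s-trans enal gives the extended potassium dienolate, whose O-acylation should deliver the (1E)-dienyl acetate.

Step 7
Reactants: 7 (E)-N'-{[(5R)-2-methyl-5-(4-methyl-2-oxo-1,3-dioxolan-4-yl)cyclopent-1-en-1-yl]methylidene}-2-(trifluoromethyl)benzenesulfonohydrazide; 9 (1E)-3-methylbuta-1,3-dien-1-yl acetate
Product: 12 8α-acetoxy-6,8aβ-dimethyl-3α-(4-methyl-2-oxo-1,3-dioxolan-4-yl)-1,2,3,5,8,8a-hexahydroazulene, via vinyldiazomethane 10 (not isolated), via cis-divinylcyclopropane 11 (not isolated)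
Conditions: NaH (1.5 equiv), dirhodium tetrakis[1-(4-bromophenyl)-2,2-diphenylcyclopropanecarboxylate] (2 mol %, the enantiomer that furnishes 11), 9 (5 equiv), CH2Cl2, −40 °C → rt; then toluene, 100 °C
Reagents that add atoms: none
Why: Proposed new method: NaH converts 7 into its sodium salt, which loses sulfinate at low temperature to give vinyldiazomethane 10; the dirhodium catalyst turns 10 into an acceptor-free vinylcarbene that cyclopropanates the 1,1-disubstituted terminal alkene of 9 to cis-divinylcyclopropane 11, and 11 undergoes a boat-type [3,3] (Cope) shift on heating, the closest known reaction types being the tandem cyclopropanation/Cope (4+3) annulation of vinyldiazoacetates with dienes and the cyclopropanation of alkenes by carbenes released from N-sulfonylhydrazones, neither of which is claimed here to extend to a fully β-substituted cyclic vinylcarbene without acceptor group made from an enal. The seven-membered ring is closed by an intermolecular two-bond annulation, C4–C5 in the carbene transfer and C8–C8a in the sigmatropic step, which breaks the cyclopropane bond and leaves the C3a=C4 and C6=C7 alkenes. The C8/C8a relationship follows from the boat transition state, in which the (E)-acetoxy group and ring carbon C1 are both exo and therefore end up cis (acetate α, angular methyl β), so the geometry of 9 controls it. The absolute sense at C8a relative to C3 is fixed in the cyclopropanation (face of the carbene carbon) and should be governed by the chiral carboxylate ligands, because the C3 stereocentre lies two bonds from the carbene carbon and the Cope step is stereospecific. The step needs site selectivity (the 1,1-disubstituted alkene is more electron-rich and less hindered than the trans enol acetate alkene, and 9 is in excess), cis selectivity in the cyclopropane (the acetoxyvinyl arm, not the methyl, cis to the cyclopentenyl group) and suppression of the 1,5-electrocyclisation of 10 to a 3H-pyrazole, which the fully substituted β-carbon and the cold release of 10 in the presence of the catalyst should slow. The methyl group on the cyclopentenyl terminus points inward in the boat and raises the Cope barrier, which is why a heating stage follows.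

Step 8
Reactants: 12 8α-acetoxy-6,8aβ-dimethyl-3α-(4-methyl-2-oxo-1,3-dioxolan-4-yl)-1,2,3,5,8,8a-hexahydroazulene
Product: 13 3α-(1,2-dihydroxypropan-2-yl)-6,8aβ-dimethyl-1,2,3,5,8,8a-hexahydroazulen-8α-ol
Conditions: K2CO3 (cat.), MeOH, rt
Reagents that add atoms: none
Why: Base-catalysed transesterification with methanol should remove the acetate and open the cyclic carbonate in one operation without touching the skipped diene or any stereocentre.

Step 9
Reactants: 13 3α-(1,2-dihydroxypropan-2-yl)-6,8aβ-dimethyl-1,2,3,5,8,8a-hexahydroazulen-8α-ol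
Product: 14 6α,7α-epoxy-3α-(1,2-dihydroxypropan-2-yl)-6β,8aβ-dimethyl-1,2,3,5,6,7,8,8a-octahydroazulen-8α-ol
Conditions: VO(acac)2 (5 mol %), t-BuOOH (1.1 equiv), CH2Cl2, 0 °C
Reagents that add atoms: tert-butyl hydroperoxide (CC(C)(C)OO)
Why: Hydroxyl-directed vanadium-catalysed epoxidation should deliver oxygen from the vanadium alkoxide of the C8 hydroxyl to the allylic C6=C7 alkene on the face of that hydroxyl (α), much faster than to the merely homoallylic C3a=C4 alkene.

Step 10
Reactants: 14 6α,7α-epoxy-3α-(1,2-dihydroxypropan-2-yl)-6β,8aβ-dimethyl-1,2,3,5,6,7,8,8a-octahydroazulen-8α-ol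
Product: 15 6α,7α-epoxy-3α-(1,2-dihydroxypropan-2-yl)-6β,8aβ-dimethyl-trans-decahydroazulen-8α-ol (H-3a α)
Conditions: [Ir(cod)(PCy3)(py)]PF6 (5 mol %), H2 (1 atm), CH2Cl2, rt
Reagents that add atoms: none
Why: Hydroxyl-directed hydrogenation with Crabtree's catalyst should add H2 to the trisubstituted C3a=C4 alkene from the α face, where iridium is held by the homoallylic C8 hydroxyl and the tertiary hydroxyl of the C3 substituent, giving H-3a α and thus the trans ring fusion.

Step 11
Reactants: 15 6α,7α-epoxy-3α-(1,2-dihydroxypropan-2-yl)-6β,8aβ-dimethyl-trans-decahydroazulen-8α-ol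
Product: 16 3α-acetyl-6α,7α-epoxy-6β,8aβ-dimethyl-trans-decahydroazulen-8α-ol
Conditions: NaIO4, THF/H2O, 0 °C → rt
Reagents that add atoms: none
Why: Malaprade cleavage of the 1,2-diol should unveil the methyl ketone and erase the epimeric carbinol centre, the neutral conditions leaving the epoxy alcohol intact.

Step 12
Reactants: 16 3α-acetyl-6α,7α-epoxy-6β,8aβ-dimethyl-trans-decahydroazulen-8α-ol; 17 triethyl 4-phosphonocrotonate
Product: 18 ethyl (2E,4E)-5-(6α,7α-epoxy-8α-hydroxy-6β,8aβ-dimethyl-trans-decahydroazulen-3α-yl)hexa-2,4-dienoate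
Conditions: LiN(SiMe3)2 (3 equiv), 17 (3 equiv), THF, −78 °C → rt
Reagents that add atoms: none
Why: Vinylogous Horner–Wadsworth–Emmons olefination with the stabilised phosphonate anion should give the (2E,4E)-dienoate, the new trisubstituted alkene forming with the ring trans to the ester chain, while C3, which is α to the ketone, already has the thermodynamically preferred configuration (trans to C4).

Step 13
Reactants: 18 ethyl (2E,4E)-5-(6α,7α-epoxy-8α-hydroxy-6β,8aβ-dimethyl-trans-decahydroazulen-3α-yl)hexa-2,4-dienoate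
Product: 19 6α,7α-epoxy-3α-[(2E,4E)-6-hydroxy-6-methylhepta-2,4-dien-2-yl]-6β,8aβ-dimethyl-trans-decahydroazulen-8α-ol
Conditions: MeLi (5 equiv), THF, −78 → −40 °C
Reagents that add atoms: methyllithium ([Li]C)
Why: Double 1,2-addition of methyllithium to the ester should give the tertiary allylic alcohol, the hindered trisubstituted epoxide next to the lithium alkoxide being inert at low temperature.

Step 14
Reactants: 19 6α,7α-epoxy-3α-[(2E,4E)-6-hydroxy-6-methylhepta-2,4-dien-2-yl]-6β,8aβ-dimethyl-trans-decahydroazulen-8α-ol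
Product: 20 8α-acetoxy-6α,7α-epoxy-3α-[(2E,4E)-6-hydroxy-6-methylhepta-2,4-dien-2-yl]-6β,8aβ-dimethyl-trans-decahydroazulene (CNP0265175.2)
Conditions: Ac2O (1.5 equiv), pyridine, DMAP (cat.), CH2Cl2, 0 °C → rt
Reagents that add atoms: acetic anhydride (CC(=O)OC(C)=O)
Why: DMAP-catalysed acylation should acetylate the secondary C8 hydroxyl selectively, the tertiary allylic hydroxyl being far less reactive.

**Compound list**

1 | (4R)-limonene 1,2-oxide (cis/trans mixture) | CC12OC1C[C@@H](CC2)C(C)=C | starting material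
2 | (4R)-1-methyl-4-(prop-1-en-2-yl)cyclohexane-1,2-diol (trans-diol) | CC1(O)C(O)C[C@@H](CC1)C(C)=C | intermediate
3 | (3R)-6-oxo-3-(prop-1-en-2-yl)heptanal | O=CC[C@@H](CCC(C)=O)C(C)=C | intermediate
4 | (5S)-2-methyl-5-(prop-1-en-2-yl)cyclopent-1-ene-1-carbaldehyde | CC1=C(C=O)[C@@H](CC1)C(C)=C | intermediate
5 | (5R)-5-(1,2-dihydroxypropan-2-yl)-2-methylcyclopent-1-ene-1-carbaldehyde (carbinol epimers) | CC1=C(C=O)[C@@H](CC1)C(C)(O)CO | intermediate
6 | (5R)-2-methyl-5-(4-methyl-2-oxo-1,3-dioxolan-4-yl)cyclopent-1-ene-1-carbaldehyde | CC1=C(C=O)[C@@H](CC1)C1(C)COC(=O)O1 | intermediate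
7 | (E)-N-[2-(trifluoromethyl)phenyl]sulfonylhydrazone of 6 | CC1=C(/C=N/NS(=O)(=O)c2ccccc2C(F)(F)F)[C@@H](CC1)C1(C)COC(=O)O1 | intermediate
8 | 3-methylbut-2-enal | CC(C)=CC=O | starting material
9 | (1E)-3-methylbuta-1,3-dien-1-yl acetate | CC(=C)/C=C/OC(C)=O | intermediate
10 | (5R)-1-(diazomethyl)-2-methyl-5-(4-methyl-2-oxo-1,3-dioxolan-4-yl)cyclopent-1-ene | CC1=C(C=[N+]=[N-])[C@@H](CC1)C1(C)COC(=O)O1 | intermediate
11 | (E)-2-{1-methyl-2-[(5R)-2-methyl-5-(4-methyl-2-oxo-1,3-dioxolan-4-yl)cyclopent-1-en-1-yl]cyclopropyl}ethenyl acetate, cyclopentenyl and acetoxyvinyl groups cis | CC1=C([C@@H]2C[C@]2(C)/C=C/OC(C)=O)[C@@H](CC1)C1(C)COC(=O)O1 | intermediate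
12 | 8α-acetoxy-6,8aβ-dimethyl-3α-(4-methyl-2-oxo-1,3-dioxolan-4-yl)-1,2,3,5,8,8a-hexahydroazulene | CC(=O)O[C@@H]1C=C(C)CC=C2[C@H](C3(C)COC(=O)O3)CC[C@]12C | intermediate
13 | 3α-(1,2-dihydroxypropan-2-yl)-6,8aβ-dimethyl-1,2,3,5,8,8a-hexahydroazulen-8α-ol | O[C@@H]1C=C(C)CC=C2[C@H](C(C)(O)CO)CC[C@]12C | intermediate
14 | 6α,7α-epoxy-3α-(1,2-dihydroxypropan-2-yl)-6β,8aβ-dimethyl-1,2,3,5,6,7,8,8a-octahydroazulen-8α-ol | O[C@@H]1[C@@H]2O[C@]2(C)CC=C2[C@H](C(C)(O)CO)CC[C@]12C | intermediate
15 | 6α,7α-epoxy-3α-(1,2-dihydroxypropan-2-yl)-6β,8aβ-dimethyl-trans-decahydroazulen-8α-ol | O[C@@H]1[C@@H]2O[C@]2(C)CC[C@H]2[C@H](C(C)(O)CO)CC[C@]12C | intermediate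
16 | 3α-acetyl-6α,7α-epoxy-6β,8aβ-dimethyl-trans-decahydroazulen-8α-ol | O[C@@H]1[C@@H]2O[C@]2(C)CC[C@H]2[C@H](C(C)=O)CC[C@]12C | intermediate
17 | triethyl 4-phosphonocrotonate, ethyl (E)-4-(diethoxyphosphoryl)but-2-enoate | CCOC(=O)/C=C/CP(=O)(OCC)OCC | starting material
18 | ethyl (2E,4E)-5-(6α,7α-epoxy-8α-hydroxy-6β,8aβ-dimethyl-trans-decahydroazulen-3α-yl)hexa-2,4-dienoate | O[C@@H]1[C@@H]2O[C@]2(C)CC[C@H]2[C@H](/C(C)=C/C=C/C(=O)OCC)CC[C@]12C | intermediate
19 | 6α,7α-epoxy-3α-[(2E,4E)-6-hydroxy-6-methylhepta-2,4-dien-2-yl]-6β,8aβ-dimethyl-trans-decahydroazulen-8α-ol | O[C@@H]1[C@@H]2O[C@]2(C)CC[C@H]2[C@H](/C(C)=C/C=C/C(C)(C)O)CC[C@]12C | intermediate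
20 | 8α-acetoxy-6α,7α-epoxy-3α-[(2E,4E)-6-hydroxy-6-methylhepta-2,4-dien-2-yl]-6β,8aβ-dimethyl-trans-decahydroazulene (CNP0265175.2) | CC(=O)O[C@@H]1[C@@H]2O[C@]2(C)CC[C@H]2[C@H](/C(C)=C/C=C/C(C)(C)O)CC[C@]12C | target

**Count**

Total steps: 14. Longest linear sequence: 13 steps (1 → 20 through steps 1–5 and 7–14); step 6 is a one-step side branch.

**Steps most likely to fail**

Step 7 (proposed new method). What may go wrong: low cis selectivity in the cyclopropanation; wrong or weak facial selectivity at the carbene carbon, since the required adduct places the diene unit on the face of the C3 substituent; cyclisation of the diazoalkene to a pyrazole; carbene dimerisation. The fallback uses known chemistry and makes the carbene a donor/acceptor carbenoid with a temporary ester on C4. It sets out from 6 and comes back at 15.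
- Luche reduction of 6 (NaBH4, CeCl3·7H2O, MeOH) gives (5R)-[2-methyl-5-(4-methyl-2-oxo-1,3-dioxolan-4-yl)cyclopent-1-en-1-yl]methanol F1.
- Methyl chloroformate and pyridine give the allyl methyl carbonate F2.
- Decarboxylative carbonylation (Pd(OAc)2, PPh3, CO) gives the β,γ-unsaturated methyl ester F3.
- Diazo transfer (4-acetamidobenzenesulfonyl azide, DBU, MeCN) gives the vinyldiazoacetate F4.
- F4 and 9 with dirhodium tetrakis[(R)-N-(4-dodecylphenylsulfonyl)prolinate] in hexane, then heating, should give by the established cyclopropanation/Cope sequence the C4 methyl ester analogue of 12, F5.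
- K2CO3 in MeOH gives the triol ester F6, and VO(acac)2 with t-BuOOH its 6α,7α-epoxide F7.
- Directed hydrogenation with [Ir(cod)(PCy3)(py)]PF6 saturates the tetrasubstituted enoate from the α face to the trans-fused ester F8 (configuration at C4 irrelevant).
- LiOH gives the acid F9.
- Photoredox hydrodecarboxylation (9-mesityl-10-methylacridinium tetrafluoroborate, diphenyl disulfide, base, blue light) removes the helper and gives 15.

Step 10. What may go wrong: Lewis-acid-type opening or rearrangement of the trisubstituted epoxide by the cationic iridium species; catalyst deactivation by chelation to the triol; hydrogen delivery to the β face. The fallback abandons hydroxyl direction for a stepwise hydrogen atom transfer hydrogenation (tris(dipivaloylmethanato)manganese Mn(dpm)3, PhSiH3, t-BuOOH, i-PrOH). This proceeds through the tertiary C3a radical and should settle on the more stable trans ring fusion under neutral conditions that spare the epoxide. It sets out from 14 and comes back at 15 without a new compound.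

Step 12. What may go wrong: slow addition to the hindered methyl ketone with competing enolisation; incomplete E selectivity at the new trisubstituted alkene. The fallback sets out from 16 and comes back at 19, bypassing 18 and step 13.
- Boron–Wittig olefination of 16 with lithiated bis(pinacolato)borylmethane (lithium 2,2,6,6-tetramethylpiperidide, THF) should give the (E)-alkenyl boronate, 6α,7α-epoxy-6β,8aβ-dimethyl-3α-[(E)-1-(4,4,5,5-tetramethyl-1,3,2-dioxaborolan-2-yl)prop-1-en-2-yl]-trans-decahydroazulen-8α-ol F10.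
- Suzuki–Miyaura coupling of F10 with (E)-4-iodo-2-methylbut-3-en-2-ol (Pd(PPh3)4, K3PO4, THF/H2O) gives 19 with retention of both alkene geometries.

**Further compounds**

F1 | step 7 | (5R)-[2-methyl-5-(4-methyl-2-oxo-1,3-dioxolan-4-yl)cyclopent-1-en-1-yl]methanol | CC1=C(CO)[C@@H](CC1)C1(C)COC(=O)O1
F2 | step 7 | methyl [(5R)-2-methyl-5-(4-methyl-2-oxo-1,3-dioxolan-4-yl)cyclopent-1-en-1-yl]methyl carbonate | CC1=C(COC(=O)OC)[C@@H](CC1)C1(C)COC(=O)O1
F3 | step 7 | methyl 2-[(5R)-2-methyl-5-(4-methyl-2-oxo-1,3-dioxolan-4-yl)cyclopent-1-en-1-yl]acetate | CC1=C(CC(=O)OC)[C@@H](CC1)C1(C)COC(=O)O1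
F4 | step 7 | methyl 2-diazo-2-[(5R)-2-methyl-5-(4-methyl-2-oxo-1,3-dioxolan-4-yl)cyclopent-1-en-1-yl]acetate | CC1=C(C(=[N+]=[N-])C(=O)OC)[C@@H](CC1)C1(C)COC(=O)O1
F5 | step 7 | methyl 8α-acetoxy-6,8aβ-dimethyl-3α-(4-methyl-2-oxo-1,3-dioxolan-4-yl)-1,2,3,5,8,8a-hexahydroazulene-4-carboxylate | CC(=O)O[C@@H]1C=C(C)CC(C(=O)OC)=C2[C@H](C3(C)COC(=O)O3)CC[C@]12C
F6 | step 7 | methyl 3α-(1,2-dihydroxypropan-2-yl)-8α-hydroxy-6,8aβ-dimethyl-1,2,3,5,8,8a-hexahydroazulene-4-carboxylate | O[C@@H]1C=C(C)CC(C(=O)OC)=C2[C@H](C(C)(O)CO)CC[C@]12C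
F7 | step 7 | methyl 6α,7α-epoxy-3α-(1,2-dihydroxypropan-2-yl)-8α-hydroxy-6β,8aβ-dimethyl-1,2,3,5,6,7,8,8a-octahydroazulene-4-carboxylate | O[C@@H]1[C@@H]2O[C@]2(C)CC(C(=O)OC)=C2[C@H](C(C)(O)CO)CC[C@]12C
F8 | step 7 | methyl 6α,7α-epoxy-3α-(1,2-dihydroxypropan-2-yl)-8α-hydroxy-6β,8aβ-dimethyl-trans-decahydroazulene-4-carboxylate | O[C@@H]1[C@@H]2O[C@]2(C)CC(C(=O)OC)[C@H]2[C@H](C(C)(O)CO)CC[C@]12C
F9 | step 7 | 6α,7α-epoxy-3α-(1,2-dihydroxypropan-2-yl)-8α-hydroxy-6β,8aβ-dimethyl-trans-decahydroazulene-4-carboxylic acid | O[C@@H]1[C@@H]2O[C@]2(C)CC(C(O)=O)[C@H]2[C@H](C(C)(O)CO)CC[C@]12C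
F0 | step 10 | none | none
F10 | step 12 | 6α,7α-epoxy-6β,8aβ-dimethyl-3α-[(E)-1-(4,4,5,5-tetramethyl-1,3,2-dioxaborolan-2-yl)prop-1-en-2-yl]-trans-decahydroazulen-8α-ol | O[C@@H]1[C@@H]2O[C@]2(C)CC[C@H]2[C@H](/C(C)=C/B3OC(C)(C)C(C)(C)O3)CC[C@]12C
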